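A second end group cannot join two partners. With 1.00 equiv of them facing the first end groups and 0.500 equiv of third end groups as well, they are the limiting reagent, and the split depends on who is present when they react.

| flask | first end groups | second end groups | third end groups | protic impurity | remark | time |
|---|---|---|---|---|---|---|
| blue | 0.30 M | 1 equiv | 0.50 equiv | 0.030 M | run made earlier |  |
| amber | 0.20 M | 1 equiv | 0.50 equiv | 0.030 M | run made earlier |  |
| grey | 0.45 M | 1 equiv | 0.50 equiv | 0.030 M | run made earlier |  |
| teal | 0.30 M | 1 equiv | 0.75 equiv | 0.030 M | run made earlier |  |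
| noon | 0.30 M | 1.00 equiv (fed, over 2.5 h) | 0.500 equiv | 0.0300 M | all else is in the flask from the start; the feed brings no volume worth counting | 6.0 h |
| dusk | 0.30 M (fed, over 2.5 h) | 1.00 equiv | 0.500 equiv | 0.0300 M | all else is in the flask from the start; the feed brings no volume worth counting | 6.0 h |
| summer | 0.30 M | 1.00 equiv | 0.500 equiv | 0.0300 M | everything together at the start | 6.0 h |

| run | time / h | links / % | first end groups / % |
|---|---|---|---|
| blue | 0.250 | 67.1 | 32.8 |
| blue | 0.417 | 67.5 | 31.5 |
| blue | 0.667 | 68.3 | 31.6 |
| blue | 1.00 | 67.6 | 31.8 |
| blue | 1.50 | 67.2 | 31.5 |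
| blue | 2.50 | 66.3 | 31.4 |
| blue | 4.00 | 65.5 | 31.7 |
| amber | 0.250 | 64.6 | 35.3 |
| amber | 0.667 | 68.1 | 31.8 |
| amber | 1.33 | 66.7 | 31.8 |
| amber | 2.00 | 66.8 | 31.5 |
| amber | 3.00 | 66.3 | 31.4 |
| amber | 4.00 | 65.5 | 31.8 |
| amber | 5.00 | 64.5 | 31.2 |
| grey | 0.250 | 68.3 | 32.5 |
| grey | 0.667 | 67.9 | 31.2 |
| grey | 1.33 | 67.4 | 31.9 |
| grey | 2.00 | 66.7 | 31.9 |
| grey | 3.00 | 65.9 | 31.7 |
| grey | 4.00 | 65.1 | 31.9 |
| grey | 5.00 | 64.6 | 31.3 |
| teal | 0.417 | 58.7 | 40.8 |
| teal | 1.33 | 58.5 | 41.1 |
| teal | 2.00 | 58.1 | 40.9 |
| teal | 3.00 | 57.0 | 40.3 |
| teal | 5.00 | 56.0 | 40.6 |

(readings scatter by 0.3 percentage points)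

- the numbers in the tables scatter with a standard deviation of 0.3 percentage points

- the flask that comes out highest in amount of links, in percent of the first end groups charged, or "all alike" when all lie within 1.5 percentage points (noon / dusk / summer / all alike)
- links at the end, in percent of the first end groups charged, noon
- links at the end, in percent of the first end groups charged, dusk
- links at the end, in percent of the first end groups charged, summer

I read the runs as a ladder of times. The contest is the fastest rung: in blue, first end groups read 32.8% at 0.250 h and 31.8% at 1.00 h, so the contest is nearly over early, and the feed of 2.5 h lasts ten times as long. The slowest rung is a drain on the links, which in blue lose a fraction 0.0123 h⁻¹. So I put summer, blue's twin, at 63.9%. For noon I have to assume that it keeps blue's split; on that assumption its links are younger by 1.25 h on average, which gives 64.9%.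

Dusk is another matter. Because the contest is far shorter than the feed, third end groups should take their charge of second end groups while the feed has barely begun. That leaves 0.500, which I call the leftover share: second end groups minus third end groups, as a fraction of the first end groups charged. With the drain counted over the whole 6.0 h, a little too long, I expect 0.463 of the charge as links in dusk, and noon highest.

The forecast says all alike, with 64.7%, 64.5% and 63.9% for noon, dusk and summer: “Exchange is quick compared with the feed, so all flasks reach the same equilibrium”. Here I differ from it on dusk.

Noon gives 69.3%, dusk 45.0% and summer 63.9%, so noon comes out highest. My assumption for noon fails: it does not keep the split of summer, blue's twin, for its first end groups end at 26.8% against 31.6% in summer, and its links stand 4.4 points above my reckoning.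

    first end groups + second end groups → links (k = 1.33 L mol⁻¹ min⁻¹)
    second end groups + third end groups → links of the second sort (k = 1.15 L mol⁻¹ min⁻¹)
    links ⇌ isomer of the product (K = 2.90, k = 1.95 × 10⁻⁴ min⁻¹)
    second end groups + protic impurity → quenched reagent (k = 0.0450 L mol⁻¹ min⁻¹)
    third end groups ⇌ dormant form (K = 5.24, k = 0.00340 min⁻¹)

In dusk, half of the turnover of second with third end groups is done by 2.32 min, against 0.740 h for the making of links. Third end groups stand at 0.0696% of their charge at the end of the feed. Dusk's leftover share of 0.500, less 0.0290 as quenched reagent, meets links plus isomer of the product at 47.8. In a flask like dusk with 0.120 equiv of third end groups, the leftover share is 0.880, quenched reagent takes 0.0558, and links plus isomer of the product reach 82.5.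

All runs are calculated on assumed constants; scatter was added.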